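The retrosynthesis returns the three phenols to methyl ethers and the benzylic CH2 at chain carbon C1 to a ketone. It then cuts C3–C4 of the fourteen-carbon chain, C1–C2, the bond from the bridging oxygen to ring B carbon B3, and C13–C14.
Enabling feature: C1 sits on ring B carbon B1, ortho to the oxygen-bearing carbon B2. As a ketone it makes C2=C3 an aryl vinyl ketone, and the unsubstituted terminus C3 accepts a nucleophilic primary radical at C4.
Forward: a Wittig reaction and hydrogenation place C4–C14 on ring A, and an Ullmann coupling joins ring A to the brominated, methylated ring B aldehyde. The alcohol is then converted to the iodide, and vinyl Grignard addition and oxidation install C1–C3.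
The only ring formed, the 21-membered macrocycle, closes last by endo radical conjugate addition. Ionic hydrogenation and BBr3 demethylation finish the synthesis.
Stereochemistry: the target has no stereocentre and no alkene. The Wittig E/Z mixture is hydrogenated and the racemic carbinol is oxidised, so nothing needs control.

Key step: step 10

Remark: chain carbons are numbered C1 (on ring B) to C14 (on ring A). Ring B positions are B1 (chain), B2 (O), B3 (O-aryl) and B5 (O). Compounds 1, 3, 7 and 12 are taken to be catalogue items.

Step 1
Reactants: 1 10-bromodecan-1-ol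
Product: 2 (10-hydroxydecyl)triphenylphosphonium bromide
Conditions: PPh3, MeCN, reflux
Reagents that add atoms: triphenylphosphine, c1ccc(cc1)P(c1ccccc1)c1ccccc1
Why: SN2 quaternisation of triphenylphosphine by an unhindered primary bromide is the standard entry to Wittig salts and leaves the remote hydroxyl group untouched.

Step 2
Reactants: 2 (10-hydroxydecyl)triphenylphosphonium bromide; 3 3-hydroxy-5-methoxybenzaldehyde
Product: 5 3-(11-hydroxyundec-1-en-1-yl)-5-methoxyphenol (E/Z mixture), via alkoxide ylide 4 (not isolated)
Conditions: 2 (1.2 equiv), KOtBu (3.5 equiv), THF, 0 °C; then 3, 0 °C to rt; aq NH4Cl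
Reagents that add atoms: none
Why: In this Wittig olefination the excess KOtBu takes up both hydroxyl protons, the non-stabilised ylide still attacks the formyl group because a meta phenoxide cannot donate into it, and the alkene geometry is irrelevant since the double bond is saturated next.

Step 3
Reactants: 5 3-(11-hydroxyundec-1-en-1-yl)-5-methoxyphenol
Product: 6 3-(11-hydroxyundecyl)-5-methoxyphenol
Conditions: H2 (1 atm), Pd/C, EtOH, rt
Reagents that add atoms: none
Why: Heterogeneous catalytic hydrogenation saturates the styrene-type double bond under conditions that leave the arene, the aryl methyl ether and the primary alcohol alone.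

Step 4
Reactants: 7 2-hydroxy-5-methoxybenzaldehyde
Product: 8 3-bromo-2-hydroxy-5-methoxybenzaldehyde
Conditions: Br2, NaOAc, AcOH, rt
Reagents that add atoms: bromine, BrBr
Why: Electrophilic aromatic bromination is steered by the free phenol, the strongest donor on the ring, to its only open ortho position B3 because the para position carries the methoxy group, and NaOAc buffers the acid released.

Step 5
Reactants: 8 3-bromo-2-hydroxy-5-methoxybenzaldehyde
Product: 9 3-bromo-2,5-dimethoxybenzaldehyde
Conditions: MeI, K2CO3, DMF, rt
Reagents that add atoms: iodomethane, CI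
Why: Williamson O-methylation proceeds readily because the ortho formyl and bromo groups make the phenol acidic enough for carbonate to deprotonate it.

Step 6
Reactants: 6 3-(11-hydroxyundecyl)-5-methoxyphenol; 9 3-bromo-2,5-dimethoxybenzaldehyde
Product: 10 3-[3-(11-hydroxyundecyl)-5-methoxyphenoxy]-2,5-dimethoxybenzaldehyde
Conditions: CuI (10 mol %), N,N-dimethylglycine hydrochloride (30 mol %), Cs2CO3, 1,4-dioxane, 100 °C, Ar
Reagents that add atoms: none
Why: In this ligand-accelerated Ullmann diaryl ether coupling Cs2CO3 deprotonates only the phenol, so the copper phenoxide rather than the aliphatic alcohol is arylated, and the non-enolisable aldehyde tolerates the carbonate base.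

Step 7
Reactants: 10 3-[3-(11-hydroxyundecyl)-5-methoxyphenoxy]-2,5-dimethoxybenzaldehyde
Product: 11 3-[3-(11-iodoundecyl)-5-methoxyphenoxy]-2,5-dimethoxybenzaldehyde
Conditions: I2, PPh3, imidazole, CH2Cl2, 0 °C to rt
Reagents that add atoms: iodine, II
Why: The Appel-type iodination (Garegg–Samuelsson conditions) activates the primary alcohol as its alkoxyphosphonium salt, which iodide displaces by SN2, while the aldehyde and the aryl ethers are inert.

Step 8
Reactants: 11 3-[3-(11-iodoundecyl)-5-methoxyphenoxy]-2,5-dimethoxybenzaldehyde; 12 vinylmagnesium bromide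
Product: 13 rac-1-{3-[3-(11-iodoundecyl)-5-methoxyphenoxy]-2,5-dimethoxyphenyl}prop-2-en-1-ol
Conditions: 12 (1.3 equiv), THF, −78 °C; aq NH4Cl
Reagents that add atoms: none
Why: Grignard 1,2-addition to the aldehyde at −78 °C is far faster than any uncatalysed attack of a vinyl Grignard reagent on a primary alkyl iodide, and the new carbinol centre at C1 forms as a racemate that the next step erases.

Step 9
Reactants: 13 rac-1-{3-[3-(11-iodoundecyl)-5-methoxyphenoxy]-2,5-dimethoxyphenyl}prop-2-en-1-ol
Product: 14 1-{3-[3-(11-iodoundecyl)-5-methoxyphenoxy]-2,5-dimethoxyphenyl}prop-2-en-1-one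
Conditions: activated MnO2 (20 equiv), CH2Cl2, rt; filtration through Celite, used at once
Reagents that add atoms: none
Why: MnO2 oxidation is selective for allylic and benzylic carbinols, runs under neutral heterogeneous conditions that spare the alkyl iodide, and needs only filtration, which suits a vinyl ketone prone to polymerisation.

Step 10
Reactants: 14 1-{3-[3-(11-iodoundecyl)-5-methoxyphenoxy]-2,5-dimethoxyphenyl}prop-2-en-1-one
Product: 15 macrocyclic aryl ketone (ring A and ring B joined by the ether oxygen and by the chain B1–C(=O)–(CH2)13–ring A)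
Conditions: Bu3SnH (1.3 equiv) and AIBN (0.2 equiv) in benzene, added by syringe pump over 12 h to 14 (2 mM) in degassed benzene, reflux
Reagents that add atoms: none
Why: Stannyl radicals generated from AIBN and Bu3SnH abstract iodine from C4, the nucleophilic primary radical adds to the unsubstituted terminal carbon C3 of the electron-poor aryl vinyl ketone, and the delocalised radical at C2 next to the carbonyl takes hydrogen from Bu3SnH, which regenerates the stannyl radical and carries the chain. The closest known reaction type is the tin hydride mediated Giese-type macrocyclisation of ω-iodoalkyl enones and acrylates, established for rings of up to about twenty members, so this case is the same reaction on a slightly longer tether. The single ring closes in the 21-endo-trig mode, because the 20-exo alternative would require attack at the substituted carbon C2 against both polarity and sterics and would leave an unstabilised primary radical. No stereocentre is created. Cyclisation must outrun hydrogen transfer to the C4 radical and intermolecular addition: slow stannane addition secures the first, high dilution secures the second, and the polarity match between alkyl radical and enone keeps the addition fast. Initiation is chemoselective because stannyl radicals abstract iodine from the C–I bond much faster than they engage the enone or the aryl ethers.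

Step 11
Reactants: 15 macrocyclic aryl ketone
Product: 17 macrocyclic trimethyl ether (ring A and ring B joined by the ether oxygen and an unbroken (CH2)14 chain), via benzylic alcohol 16 (not isolated)
Conditions: Et3SiH (5 equiv), TFA, CH2Cl2, 0 °C to rt
Reagents that add atoms: none
Why: In this ionic hydrogenation the protonated ketone accepts hydride from the silane, the resulting alcohol ionises to a benzylic cation stabilised by the ortho methoxy group at B2, and a second hydride transfer gives the methylene group.

Step 12
Reactants: 17 macrocyclic trimethyl ether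
Product: 18 target CNP0393720.0
Conditions: BBr3 (6 equiv), CH2Cl2, −78 °C to rt, Ar; then ice-water
Reagents that add atoms: none
Why: In this Lewis acid ether cleavage BBr3 coordinates each methoxy oxygen and bromide removes the methyl group by SN2, whereas the diaryl ether offers no sp3 carbon for attack and survives, and the argon atmosphere protects the hydroquinone of ring B.

Compound list
1 | 10-bromodecan-1-ol | OCCCCCCCCCCBr | starting material
2 | (10-hydroxydecyl)triphenylphosphonium bromide | [Br-].OCCCCCCCCCC[P+](c1ccccc1)(c1ccccc1)c1ccccc1 | intermediate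
3 | 3-hydroxy-5-methoxybenzaldehyde | COc1cc(O)cc(C=O)c1 | starting material
4 | potassium 10-(triphenyl-λ5-phosphanylidene)decan-1-olate (alkoxide ylide, not isolated) | [K+].[O-]CCCCCCCCCC=P(c1ccccc1)(c1ccccc1)c1ccccc1 | intermediate
5 | 3-(11-hydroxyundec-1-en-1-yl)-5-methoxyphenol, E/Z mixture | COc1cc(O)cc(C=CCCCCCCCCCO)c1 | intermediate
6 | 3-(11-hydroxyundecyl)-5-methoxyphenol | COc1cc(O)cc(CCCCCCCCCCCO)c1 | intermediate
7 | 2-hydroxy-5-methoxybenzaldehyde | COc1ccc(O)c(C=O)c1 | starting material
8 | 3-bromo-2-hydroxy-5-methoxybenzaldehyde | COc1cc(Br)c(O)c(C=O)c1 | intermediate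
9 | 3-bromo-2,5-dimethoxybenzaldehyde | COc1cc(Br)c(OC)c(C=O)c1 | intermediate
10 | 3-[3-(11-hydroxyundecyl)-5-methoxyphenoxy]-2,5-dimethoxybenzaldehyde | COc1cc(CCCCCCCCCCCO)cc(Oc2cc(OC)cc(C=O)c2OC)c1 | intermediate
11 | 3-[3-(11-iodoundecyl)-5-methoxyphenoxy]-2,5-dimethoxybenzaldehyde | COc1cc(CCCCCCCCCCCI)cc(Oc2cc(OC)cc(C=O)c2OC)c1 | intermediate
12 | vinylmagnesium bromide | C=C[Mg]Br | starting material
13 | rac-1-{3-[3-(11-iodoundecyl)-5-methoxyphenoxy]-2,5-dimethoxyphenyl}prop-2-en-1-ol | COc1cc(CCCCCCCCCCCI)cc(Oc2cc(OC)cc(C(O)C=C)c2OC)c1 | intermediate
14 | 1-{3-[3-(11-iodoundecyl)-5-methoxyphenoxy]-2,5-dimethoxyphenyl}prop-2-en-1-one | COc1cc(CCCCCCCCCCCI)cc(Oc2cc(OC)cc(C(=O)C=C)c2OC)c1 | intermediate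
15 | 21-membered macrocyclic aryl ketone: 5-methoxy-1,3-phenylene (ring A) and 2,5-dimethoxy-1,3-phenylene (ring B) joined by O and by B1–C(=O)–(CH2)13 | COc1cc2cc(c1)Oc1cc(OC)cc(c1OC)C(=O)CCCCCCCCCCCCC2 | intermediate
16 | racemic macrocyclic benzylic alcohol, hydroxyl at C1 (not isolated) | COc1cc2cc(c1)Oc1cc(OC)cc(c1OC)C(O)CCCCCCCCCCCCC2 | intermediate
17 | macrocyclic trimethyl ether with a (CH2)14 bridge | COc1cc2cc(c1)Oc1cc(OC)cc(c1OC)CCCCCCCCCCCCCC2 | intermediate
18 | CNP0393720.0: 5-hydroxy-1,3-phenylene (ring A) and 2,5-dihydroxy-1,3-phenylene (ring B) joined by O and by (CH2)14 | Oc1cc2cc(c1)Oc1cc(O)cc(c1O)CCCCCCCCCCCCCC2 | target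

Total step count: 12.
Longest linear sequence: 10 steps (1, 2, 3, 6, 7, 8, 9, 10, 11, 12), from 10-bromodecan-1-ol 1.

Steps most likely to fail

Step 10. The stannane may quench the C4 radical before it reaches C3, the radical may add to a second molecule, or the vinyl ketone may polymerise during the long reflux. The fallback gives up the radical closure and forms the ring by olefin metathesis at C2=C3.
- It sets out from 13. Excess vinylmagnesium bromide 12 with catalytic Li2CuCl4 (THF, −20 to 0 °C, Kochi-type cross-coupling) exchanges the iodine for a vinyl group. This should give the diene 1-{2,5-dimethoxy-3-[3-methoxy-5-(tridec-12-en-1-yl)phenoxy]phenyl}prop-2-en-1-ol F1.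
- Second-generation Grubbs catalyst in dilute refluxing CH2Cl2 should close the 21-membered ring with loss of ethene, giving the macrocyclic C2=C3 allylic alcohol F2.
- H2 over Pd/C in EtOAc saturates the alkene to benzylic alcohol 16, which is isolated in this variant.
- The route is rejoined at 16, which the conditions of step 11 convert to 17. Any hydrogenolysis of the benzylic C–O bond during the hydrogenation would lead to 17 directly.

Step 6. The electron-rich, ortho-substituted bromide may engage the copper catalyst too slowly, so hydrodebromination or erosion of the aldehyde at 100 °C under base takes over. The fallback replaces the halide coupling with an oxidative Chan–Lam–Evans coupling at room temperature.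
- It sets out from 9. Miyaura borylation (B2pin2, Pd(dppf)Cl2, KOAc, 1,4-dioxane, 85 °C) should give 2,5-dimethoxy-3-(4,4,5,5-tetramethyl-1,3,2-dioxaborolan-2-yl)benzaldehyde F3.
- NaIO4 and NH4OAc in aqueous acetone release (3-formyl-2,5-dimethoxyphenyl)boronic acid F4.
- F4 is coupled with phenol 6 (Cu(OAc)2, pyridine, 4 Å molecular sieves, CH2Cl2, air, rt). The primary alcohol is a far poorer partner than the phenol under these conditions.
- The route is rejoined at 10.

Step 9. Oxidation on the MnO2 surface may stall, or the vinyl ketone may be lost to polymerisation and conjugate addition during the long contact time and concentration. The fallback reaches the enone by acyl substitution, so no oxidant meets the enone and a storable precursor precedes it.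
- It sets out from 11. Pinnick oxidation (NaClO2, NaH2PO4, 2-methylbut-2-ene, tBuOH/H2O) should give 3-[3-(11-iodoundecyl)-5-methoxyphenoxy]-2,5-dimethoxybenzoic acid F5.
- Carbonyldiimidazole followed by MeNHOMe·HCl in CH2Cl2 gives the Weinreb amide 3-[3-(11-iodoundecyl)-5-methoxyphenoxy]-N,2,5-trimethoxy-N-methylbenzamide F6.
- Vinylmagnesium bromide 12 (THF, −78 to 0 °C) is added, and an inverse quench into cold dilute HCl keeps the liberated amine from adding to the enone.
- The route is rejoined at 14.

Further compounds
F1 | step 10 | rac-1-{2,5-dimethoxy-3-[3-methoxy-5-(tridec-12-en-1-yl)phenoxy]phenyl}prop-2-en-1-ol | COc1cc(CCCCCCCCCCCC=C)cc(Oc2cc(OC)cc(C(O)C=C)c2OC)c1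
F2 | step 10 | racemic macrocyclic allylic alcohol, hydroxyl at C1, C2=C3 alkene as E/Z mixture | COc1cc2cc(c1)Oc1cc(OC)cc(c1OC)C(O)C=CCCCCCCCCCCC2
F3 | step 6 | 2,5-dimethoxy-3-(4,4,5,5-tetramethyl-1,3,2-dioxaborolan-2-yl)benzaldehyde | COc1cc(C=O)c(OC)c(c1)B2OC(C)(C)C(C)(C)O2
F4 | step 6 | (3-formyl-2,5-dimethoxyphenyl)boronic acid | COc1cc(C=O)c(OC)c(c1)B(O)O
F5 | step 9 | 3-[3-(11-iodoundecyl)-5-methoxyphenoxy]-2,5-dimethoxybenzoic acid | COc1cc(CCCCCCCCCCCI)cc(Oc2cc(OC)cc(C(=O)O)c2OC)c1
F6 | step 9 | 3-[3-(11-iodoundecyl)-5-methoxyphenoxy]-N,2,5-trimethoxy-N-methylbenzamide | COc1cc(CCCCCCCCCCCI)cc(Oc2cc(OC)cc(C(=O)N(C)OC)c2OC)c1
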